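Start with a subtraction: the three flasks share one charge and differ in temperature.

in all of them: substrate 0.046 M

|  | activator | temperature | remark | time |
|---|---|---|---|---|
| north-west | 0.040 M | −35 °C | run made earlier |  |
| north | 0.090 M | −5 °C | run made earlier |  |
| elm | 0.0598 M | 20 °C |  | 6.0 min |
| cedar | 0.0598 M | −5 °C |  | 6.0 min |
| oak | 0.0598 M | −30 °C |  | 6.0 min |

- the flask that comes out highest in amount of ring, in percent of the substrate charged, or "all alike" when all lie within 1.5 percentage points (elm / cedar / oak / all alike)
- ring at the end, in percent of the substrate charged, elm
- ring at the end, in percent of the substrate charged, cedar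
- ring at the end, in percent of the substrate charged, oak

| run | time / min | ring / % | substrate / % |
|---|---|---|---|
| north-west | 8.00 | 0.6 | 62.0 |
| north-west | 12.0 | 2.3 | 52.7 |
| north-west | 25.0 | 8.0 | 35.5 |
| north-west | 50.0 | 19.5 | 23.4 |
| north-west | 90.0 | 34.6 | 15.8 |
| north | 1.50 | 37.8 | 10.0 |
| north | 5.00 | 76.4 | 0.2 |
| north | 10.0 | 72.0 | 0.6 |
| north | 15.0 | 63.1 | 0 |
| north | 20.0 | 56.3 | 0.5 |

(standard deviation of a reading: 0.5 percentage points)

- the earlier runs were read with a standard deviation of 0.5 percentage points

Activator charged beyond substrate, over the substrate charged, gives 30.0 %; call this the surplus. If activator is spent one for one on substrate, then substrate, the smaller charge, is the limiting reagent in elm, cedar and oak. The runs lean that way: the north-west run was charged 13.0 % short of activator, and its substrate still stands at 15.8 % after 90.0 min, above that shortfall.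

Now the ring. In the north run, substrate is down to 0.2 % at 5.00 min, yet ring falls from 72.0 % at 10.0 min to 56.3 % at 20.0 min, so something is still consuming it. That run has activator to spare, so my working guess is that each ring lost takes one more activator. Then the surplus is a budget: in elm, at 20 °C, the loss may run fast, but on this guess it should stay near the surplus.

You also need the ring made before any loss. The later of those two readings lies twice as far from the start as the earlier, so a steady fractional fall runs back to the earlier reading squared over the later, 92.1 %, a reading with their scatter. Taking that value for elm too, elm ends near or above 62.1 %, so watch the activator there.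

The forecast names cedar, with elm 42 %, cedar 77 % and oak 2 %; its elm figure rests on “decay is extrapolated” and lies below my floor.

The flasks give cedar highest: elm 69.3 %, cedar 78.1 %, oak 3.69 %.

    substrate + activator → activated form (k = 2.60 M⁻¹ s⁻¹, Ea = 46.0 kJ mol⁻¹)
    activated form → ring (k = 0.160 s⁻¹, Ea = 74.0 kJ mol⁻¹)
    substrate + activated form → open dimer (k = 0.120 M⁻¹ s⁻¹, Ea = 47.0 kJ mol⁻¹)
    activator ⇌ dormant form (K = 0.650, k = 0.0300 s⁻¹, Ea = 79.0 kJ mol⁻¹, ΔH = 3.00 kJ mol⁻¹)
    activator + ring → over-reaction product (k = 0.250 M⁻¹ s⁻¹, Ea = 61.0 kJ mol⁻¹)
    (constants at 20 °C)

Elm lies above the floor, its over-reaction product at 27.6 % against a surplus of 30.0 %, with activator at 1.94 % of its charge. Now change one setting: charge cedar with 0.036 M of activator, 0.783 equiv. The surplus becomes a shortfall of 21.7 %, so about that much substrate should stay behind. That flask holds 28 % of substrate, above the shortfall, with unbound activator at 4.1 % of its charge, over-reaction product at 1.26 % and ring at 59.6 %.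

The runs were generated by integration for substances that don't exist; the scatter is artificial.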